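The constants give one concentration I want before anything else; they stand here with the flask and the questions.

    starting material + catalyst intermediate A → catalyst intermediate B (k1 = 4.10 M⁻¹ s⁻¹)
    catalyst intermediate B → by-product + catalyst intermediate C (k2 = 0.0561 s⁻¹)
    2 catalyst intermediate C ⇌ resting dimer, settled at all times (K3 = 180 M⁻¹)
    partner + free catalyst → catalyst intermediate A (k4 = 0.323 M⁻¹ s⁻¹)
    catalyst intermediate C → free catalyst + target (k5 = 0.0173 s⁻¹)

starting material 0.17 M; partner 1.20 equiv; free catalyst 2 mol%

- percent here means starting material units held: one resting dimer counts as two
- two of one species on the left: rate k times its square, two consumed each time
- a form made of two catalysts counts as two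
- charge of starting material (flask): 0.17 M

- the form that holds most of the catalyst when 5.0 % of the starting material are converted (catalyst intermediate A / catalyst intermediate C / catalyst intermediate B / free catalyst / resting dimer)
- its share of the catalyst then

Which form of the catalyst in the working round is left most slowly? At 5.0 % conversion each catalyst has turned over 2.50 times, so I take one common flux through the round, and each form then holds catalyst in inverse proportion to its exit rate. With the reagents as charged, catalyst intermediate C leaves at 62 h⁻¹, slower than catalyst intermediate B at 200 h⁻¹, free catalyst at 240 h⁻¹ and catalyst intermediate A at 2500 h⁻¹. Per unit of catalyst intermediate C, the round therefore holds 1.60 units.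

Can the resting dimer overtake it? I take the fast step as balanced: [resting dimer] is 180 M⁻¹ times [catalyst intermediate C] squared, and each dimer counts as two catalysts. The dimer therefore holds as much catalyst as catalyst intermediate C when [catalyst intermediate C] equals one over twice the balance constant, the crossover concentration 2.78 mM. Equal holdings at that point take 5.56 mM of catalyst in these two forms together, more than the catalyst charge of 3.40 mM, so in this flask the dimer stays below catalyst intermediate C, and the share is what remains to be reckoned.

How high does [catalyst intermediate C] rise? The catalyst balance, with the round and the dimer together, gives [catalyst intermediate C] as 0.566 of the crossover concentration. By my reckoning, catalyst intermediate C is the resting state with 46.3 %, more than the 26.2 % in the dimer.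

The forecast gives catalyst intermediate C at 46 %, on the view that “quasi-steady state holds”.

The simulation gives catalyst intermediate C at 46.1 %, reached at 0.0640 h. In this flask that share is 0.564 of the crossover concentration, and the resting dimer holds 26.0 %. Later in the same flask, at 0.600 h, catalyst intermediate C holds 44.3 %, which is 0.542 of the crossover concentration. That ratio times the share puts 24.0 % in the dimer, and the flask holds 24.0 % there.

All constants were set for the occasion; what happens was integrated by code.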